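The readings come from a simulation on assumed constants, and the scatter is random.

**The vessel.** A closed, stirred vessel at constant temperature holds starting material at 0.30 M, and the reagent charge is varied; I want the first product standing after 12 h.

common to all: starting material 0.30 M
- north-east: reagent 0.046 M; run made earlier
- east: reagent 0.18 M; run made earlier
- north: reagent 0.51 M; run made earlier
- teal: reagent 0.0600 M; time 12 h
- red: reagent 0.150 M; time 12 h
- ochre: reagent 0.250 M; time 12 h
- amber: reagent 0.500 M; time 12 h

- north-east (time / h: first product / %, starting material / %): 3.00: 6, 84; 6.00: 11, 84; 10.0: 6, 84; 12.0: 6, 82
- east (time / h: first product / %, starting material / %): 3.00: 19, 40; 6.00: 23, 42; 10.0: 22, 41; 12.0: 24, 44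
- north (time / h: first product / %, starting material / %): 1.50: 23, 6; 4.00: 20, 2; 8.00: 20, 2; 12.0: 18, 3

(scatter of a reading: 2 percentage points)

- "hardly changes" means that all values lie within two and a half points (for a concentration: within two and a half percent of the largest)
- a reading of starting material is of its free form alone

1. amount of first product at the end, in percent of the starting material charged for teal, red, ochre, amber, in this order
2. how the row runs (falls, then rises / falls all the way / hardly changes / rises all the way / rises, then falls)

**Reading the runs.** From 3.00 h on, the north-east and east runs show no clear trend beyond the scatter of 2 percentage points, so I read the row as a curve against charge, not time. The readings of the east run give 0.971 mole of free starting material lost per mole of reagent charged, and with less reagent than starting material, reagent looks like the limiting reagent there.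

**The share.** Pooling both runs gives 0.391 first product per free starting material lost, a selectivity I call the share.

**The curve.** My line starts at zero and climbs as share times loss per reagent times charge over starting material. It reads 7.60% at teal and 19.0% at red. Its knee lies at 0.309 M, the charge at which, on this line, the free starting material reckons down to zero. But the north run, at 0.51 M, reads 20.2% on average, a share of 0.209, lower than the pooled share. So the curve has to leave the line and come down to that level, which the line crosses at 0.160 M. I put ochre somewhat under the line's 31.7% and amber near the north level.

**The forecast.** It gives 8%, 19%, 27% and 20%, a row that rises, then falls, and says of the north run: “Excess reagent must therefore consume it, or hold it in a further form”. At ochre its figure is lower than my line's.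

**The flask.** The row is 9.07%, 19.3%, 26.2% and 20.8%; it rises, then falls, and the forecast held within the margin.

    starting material + reagent → first product + by-product (k = 0.160 M⁻¹ min⁻¹)
    starting material + reagent → other mono adduct + by-product (k = 0.160 M⁻¹ min⁻¹)
    reagent + first product → bis adduct + by-product (k = 0.0890 M⁻¹ min⁻¹)
    reagent + other mono adduct → bis adduct + by-product (k = 0.340 M⁻¹ min⁻¹)
    starting material + by-product ⇌ idle adduct, settled at all times (K = 1.10 M⁻¹)

**What ran.** In teal, each of the two steps from starting material and reagent had done half of its turnover by 0.118 h, reagent was under a fiftieth of its charge by 0.743 h, and first product stood at 9.07% at 12.0 h and still 9.07% at 120 h. The share in teal is 0.399 and in red 0.391, beside the 0.391 carried from the runs. In amber, with starting material at 2.93% and reagent at 0%, bis adduct stands at 71.2% and the share is 0.214.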